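The route rests on disconnecting the C2=C3 double bond in the pyranone ring (ring C) of flavone unit 1. The neighbouring O1–C2 bond is laid down beforehand as an aryl ester. This ester joins the ring A phenol to a ring B benzoic acid that already bears the finished, benzyl-protected flavone unit 2 at C3'. One thermal intramolecular Wittig reaction then lets the ketone-stabilised ylide carbon (future C3) olefinate that ester carbonyl (C2), closing ring C and giving the fully protected biflavone. The precursor is a 2-aroyloxy-6-benzyloxy-4-methoxyphenacylidene triphenylphosphorane, assembled from one ring A acetophenone that serves both flavone units.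

Key step: step 12

Assumption: 1-(2,6-dihydroxy-4-methoxyphenyl)ethanone is taken as a purchasable starting material; because it is symmetric, its first benzylation raises no regiochemical question.

Step 1
Reactants: 1 1-(2,6-dihydroxy-4-methoxyphenyl)ethanone
Product: 2 1-[2-(benzyloxy)-6-hydroxy-4-methoxyphenyl]ethanone
Conditions: BnBr (1.05 equiv), K2CO3 (1.2 equiv), acetone, reflux
Reagents that add atoms: benzyl bromide, BrCc1ccccc1
Why: Williamson O-alkylation of the symmetric diol should stop at the mono-ether because the remaining hydroxyl is then tied up in a strong hydrogen bond to the acetyl carbonyl, and the symmetry of 1 removes any question of regiochemistry.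

Step 2
Reactants: 2 1-[2-(benzyloxy)-6-hydroxy-4-methoxyphenyl]ethanone
Product: 3 1-[6-(benzyloxy)-2-hydroxy-3-iodo-4-methoxyphenyl]ethanone
Conditions: NIS (1.0 equiv), cat. CF3CO2H, MeCN, 0 °C, dark
Reagents that add atoms: N-iodosuccinimide, O=C1CCC(=O)N1I
Why: Electrophilic aromatic iodination should take place at C3, ortho to the chelated free phenol and flanked only by OH and OMe, in preference to C5 between the two ether groups, as is usual for 2-hydroxy-4,6-dialkoxyacetophenones, while one equivalent of NIS at 0 °C limits di-iodination.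

Step 3
Reactants: 3 1-[6-(benzyloxy)-2-hydroxy-3-iodo-4-methoxyphenyl]ethanone; 4 4-(benzyloxy)benzoyl chloride
Product: 5 1-[6-(benzyloxy)-2-hydroxy-3-iodo-4-methoxyphenyl]-3-[4-(benzyloxy)phenyl]propane-1,3-dione
Conditions: LiN(SiMe3)2 (3.2 equiv), THF, −78 → −10 °C; then 4 (1.05 equiv), −78 °C → rt; aq. NH4Cl
Reagents that add atoms: none
Why: Excess amide base turns 3 into its phenoxide–enolate dianion, whose carbon terminus undergoes crossed Claisen acylation by the aroyl chloride to give the 1,3-diketone in one flask (a direct variant of the Baker–Venkataraman sequence), and neither the aryl iodide nor the benzyl ethers react with the hindered amide.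

Step 4
Reactants: 5 1-[6-(benzyloxy)-2-hydroxy-3-iodo-4-methoxyphenyl]-3-[4-(benzyloxy)phenyl]propane-1,3-dione
Product: 6 5-(benzyloxy)-2-[4-(benzyloxy)phenyl]-8-iodo-7-methoxy-4H-chromen-4-one (the 8-iodoflavone of unit 2)
Conditions: NaOAc, AcOH, 110 °C
Reagents that add atoms: none
Why: Cyclodehydration of the 2-hydroxyaryl 1,3-diketone (attack of the phenol on the enolised aroyl carbonyl, then loss of water) closes the pyranone of unit 2 and places the iodine at C8'', and the acetate-buffered acetic acid is mild enough to keep the peri benzyl ether and the electron-rich aryl iodide.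

Step 5
Reactants: 7 methyl 4-hydroxy-3-iodobenzoate
Product: 8 methyl 4-(benzyloxy)-3-iodobenzoate
Conditions: BnBr (1.1 equiv), K2CO3 (1.5 equiv), DMF, 60 °C
Reagents that add atoms: benzyl bromide, BrCc1ccccc1
Why: Williamson O-alkylation of an unhindered, fairly acidic phenol para to an ester is routine and leaves the methyl ester and the aryl iodide alone.

Step 6
Reactants: 8 methyl 4-(benzyloxy)-3-iodobenzoate
Product: 9 methyl 4-(benzyloxy)-3-(4,4,5,5-tetramethyl-1,3,2-dioxaborolan-2-yl)benzoate
Conditions: B2pin2 (1.2 equiv), Pd(dppf)Cl2 (3 mol%), KOAc (3 equiv), 1,4-dioxane, 90 °C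
Reagents that add atoms: bis(pinacolato)diboron, CC1(C)OB(OC1(C)C)B1OC(C)(C)C(C)(C)O1
Why: Miyaura borylation of an aryl iodide runs under weakly basic KOAc conditions that tolerate the methyl ester and the benzyl ether, and the ortho alkoxy group does not block oxidative addition at the C–I bond.

Step 7
Reactants: 6 5-(benzyloxy)-2-[4-(benzyloxy)phenyl]-8-iodo-7-methoxy-4H-chromen-4-one; 9 methyl 4-(benzyloxy)-3-(4,4,5,5-tetramethyl-1,3,2-dioxaborolan-2-yl)benzoate
Product: 10 methyl 4-(benzyloxy)-3-{5-(benzyloxy)-2-[4-(benzyloxy)phenyl]-7-methoxy-4-oxo-4H-chromen-8-yl}benzoate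
Conditions: 9 (1.3 equiv), Pd(OAc)2 (5 mol%), SPhos (10 mol%), K3PO4 (3 equiv), toluene/H2O (10:1), 90 °C
Reagents that add atoms: none
Why: Suzuki–Miyaura cross-coupling forms the C3'–C8'' biaryl bond, the bulky electron-rich biarylphosphine SPhos being chosen because it promotes oxidative addition and reductive elimination at the doubly ortho-flanked C8'' iodide, while the flavone carbonyl, the ethers and the ester are inert to these conditions.

Step 8
Reactants: 10 methyl 4-(benzyloxy)-3-{5-(benzyloxy)-2-[4-(benzyloxy)phenyl]-7-methoxy-4-oxo-4H-chromen-8-yl}benzoate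
Product: 11 4-(benzyloxy)-3-{5-(benzyloxy)-2-[4-(benzyloxy)phenyl]-7-methoxy-4-oxo-4H-chromen-8-yl}benzoic acid
Conditions: LiOH·H2O (3 equiv), THF/MeOH/H2O (3:1:1), 40 °C; then 1 M HCl to pH 3
Reagents that add atoms: lithium hydroxide (hydroxide oxygen), [Li+].[OH-]
Why: Saponification (acyl–oxygen cleavage by hydroxide) of the unhindered methyl benzoate should proceed under conditions too mild to open the electron-rich 5,7-dialkoxypyranone of unit 2 or to touch the ethers.

Step 9
Reactants: 2 1-[2-(benzyloxy)-6-hydroxy-4-methoxyphenyl]ethanone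
Product: 12 2-bromo-1-[2-(benzyloxy)-6-hydroxy-4-methoxyphenyl]ethanone
Conditions: CuBr2 (2.0 equiv), EtOAc/CHCl3 (1:1), reflux
Reagents that add atoms: CuBr2 (copper dibromide), Br[Cu]Br
Why: CuBr2 in refluxing ethyl acetate/chloroform is the classical reagent for selective side-chain alpha-bromination of hydroxyacetophenones, acting on the copper-bound enol of the methyl ketone and not on the activated ring, and the product is taken on promptly before it can cyclise to a benzofuranone.

Step 10
Reactants: 12 2-bromo-1-[2-(benzyloxy)-6-hydroxy-4-methoxyphenyl]ethanone; 13 triphenylphosphine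
Product: 15 1-[2-(benzyloxy)-6-hydroxy-4-methoxyphenyl]-2-(triphenylphosphoranylidene)ethanone, via phosphonium bromide 14 (not isolated)
Conditions: 13 (1.05 equiv), CH2Cl2, rt; then aq. Na2CO3 (1 M), rt
Reagents that add atoms: none
Why: SN2 displacement of the primary phenacyl bromide by triphenylphosphine gives the phosphonium salt, whose methylene (far more acidic than the chelated phenol) is deprotonated by aqueous carbonate to the ketone-stabilised ylide, which is stable to water and keeps the free phenol.

Step 11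
Reactants: 11 4-(benzyloxy)-3-{5-(benzyloxy)-2-[4-(benzyloxy)phenyl]-7-methoxy-4-oxo-4H-chromen-8-yl}benzoic acid; 15 1-[2-(benzyloxy)-6-hydroxy-4-methoxyphenyl]-2-(triphenylphosphoranylidene)ethanone
Product: 17 3-(benzyloxy)-5-methoxy-2-[(triphenylphosphoranylidene)acetyl]phenyl 4-(benzyloxy)-3-{5-(benzyloxy)-2-[4-(benzyloxy)phenyl]-7-methoxy-4-oxo-4H-chromen-8-yl}benzoate (the O-aroyl ylide), via acid chloride 16 (not isolated)
Conditions: 11, 1-chloro-N,N,2-trimethylpropenylamine (1.1 equiv), CH2Cl2, 0 °C → rt; then 15 (1.2 equiv), Et3N (1.5 equiv), CH2Cl2, 0 °C → rt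
Reagents that add atoms: none
Why: The neutral chloroenamine converts the acid into its chloride without strong acid that could harm the flavone or the benzyl ethers, and the chloride then esterifies the phenol of 15 under amine base, the known site of acylation for 2-hydroxyphenacylidene phosphoranes because the ketone-stabilised ylide carbon is a much weaker nucleophile than the phenoxide.

Step 12
Reactants: 17 3-(benzyloxy)-5-methoxy-2-[(triphenylphosphoranylidene)acetyl]phenyl 4-(benzyloxy)-3-{5-(benzyloxy)-2-[4-(benzyloxy)phenyl]-7-methoxy-4-oxo-4H-chromen-8-yl}benzoate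
Product: 18 5-(benzyloxy)-2-{4-(benzyloxy)-3-[5-(benzyloxy)-2-(4-(benzyloxy)phenyl)-7-methoxy-4-oxo-4H-chromen-8-yl]phenyl}-7-methoxy-4H-chromen-4-one (tetra-O-benzyl biflavone)
Conditions: toluene (0.02 M), 110 °C, N2
Reagents that add atoms: none
Why: The carbanionic ylide carbon (future C3) attacks the adjacent aroyloxy carbonyl (future C2), the betaine passes through an oxaphosphetane, and cycloreversion expels triphenylphosphine oxide to leave the C2=C3 enol-ether double bond. This is the established intramolecular Wittig olefination of aryl esters by 2-acyloxyphenacylidene phosphoranes, which gives chromones and flavones on heating. Ring C forms by a 6-exo-trig attack on the ester carbonyl, and the new double bond lies inside the six-membered pyranone. No stereocentre is created. The step needs chemoselectivity for the ester carbonyl over the C4'' carbonyl of unit 2, and this is secured because only the ester is within intramolecular reach, whereas the remote C4'' carbonyl is a deactivated vinylogous ester that stabilised ylides do not attack intermolecularly. The neutral, base-free medium and the aromatic stabilisation of the emerging benzopyranone should favour olefination over O-to-C acyl transfer and spare the benzyl ethers, the methyl ethers and the finished unit 2.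

Step 13
Reactants: 18 tetra-O-benzyl biflavone
Product: 19 target
Conditions: H2 (1 atm), Pd/C (10 wt% palladium on carbon), THF/MeOH (1:1), rt
Reagents that add atoms: none
Why: Catalytic hydrogenolysis cleaves the four aryl benzyl ethers to toluene and the free phenols under neutral conditions that leave the two aryl methyl ethers, the biaryl bond and the conjugated pyranone C2=C3 bonds (which resist hydrogenation at atmospheric pressure) intact.

Compound list
1 | 1-(2,6-dihydroxy-4-methoxyphenyl)ethanone | CC(=O)c1c(O)cc(OC)cc1O | starting material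
2 | 1-[2-(benzyloxy)-6-hydroxy-4-methoxyphenyl]ethanone | CC(=O)c1c(O)cc(OC)cc1OCc1ccccc1 | intermediate
3 | 1-[6-(benzyloxy)-2-hydroxy-3-iodo-4-methoxyphenyl]ethanone | CC(=O)c1c(O)c(I)c(OC)cc1OCc1ccccc1 | intermediate
4 | 4-(benzyloxy)benzoyl chloride | O=C(Cl)c1ccc(OCc2ccccc2)cc1 | starting material
5 | 1-[6-(benzyloxy)-2-hydroxy-3-iodo-4-methoxyphenyl]-3-[4-(benzyloxy)phenyl]propane-1,3-dione | O=C(CC(=O)c1ccc(OCc2ccccc2)cc1)c1c(O)c(I)c(OC)cc1OCc1ccccc1 | intermediate
6 | 5-(benzyloxy)-2-[4-(benzyloxy)phenyl]-8-iodo-7-methoxy-4H-chromen-4-one | COc1cc(OCc2ccccc2)c2c(=O)cc(-c3ccc(OCc4ccccc4)cc3)oc2c1I | intermediate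
7 | methyl 4-hydroxy-3-iodobenzoate | COC(=O)c1ccc(O)c(I)c1 | starting material
8 | methyl 4-(benzyloxy)-3-iodobenzoate | COC(=O)c1ccc(OCc2ccccc2)c(I)c1 | intermediate
9 | methyl 4-(benzyloxy)-3-(4,4,5,5-tetramethyl-1,3,2-dioxaborolan-2-yl)benzoate | COC(=O)c1ccc(OCc2ccccc2)c(B2OC(C)(C)C(C)(C)O2)c1 | intermediate
10 | methyl 4-(benzyloxy)-3-{5-(benzyloxy)-2-[4-(benzyloxy)phenyl]-7-methoxy-4-oxo-4H-chromen-8-yl}benzoate | COC(=O)c1ccc(OCc2ccccc2)c(-c2c(OC)cc(OCc3ccccc3)c3c(=O)cc(-c4ccc(OCc5ccccc5)cc4)oc23)c1 | intermediate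
11 | 4-(benzyloxy)-3-{5-(benzyloxy)-2-[4-(benzyloxy)phenyl]-7-methoxy-4-oxo-4H-chromen-8-yl}benzoic acid | OC(=O)c1ccc(OCc2ccccc2)c(-c2c(OC)cc(OCc3ccccc3)c3c(=O)cc(-c4ccc(OCc5ccccc5)cc4)oc23)c1 | intermediate
12 | 2-bromo-1-[2-(benzyloxy)-6-hydroxy-4-methoxyphenyl]ethanone | COc1cc(O)c(C(=O)CBr)c(OCc2ccccc2)c1 | intermediate
13 | triphenylphosphine | c1ccc(cc1)P(c1ccccc1)c1ccccc1 | starting material
14 | {2-[2-(benzyloxy)-6-hydroxy-4-methoxyphenyl]-2-oxoethyl}triphenylphosphonium bromide | COc1cc(O)c(C(=O)C[P+](c2ccccc2)(c2ccccc2)c2ccccc2)c(OCc2ccccc2)c1.[Br-] | intermediate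
15 | 1-[2-(benzyloxy)-6-hydroxy-4-methoxyphenyl]-2-(triphenylphosphoranylidene)ethanone | COc1cc(O)c(C(=O)C=P(c2ccccc2)(c2ccccc2)c2ccccc2)c(OCc2ccccc2)c1 | intermediate
16 | 4-(benzyloxy)-3-{5-(benzyloxy)-2-[4-(benzyloxy)phenyl]-7-methoxy-4-oxo-4H-chromen-8-yl}benzoyl chloride | O=C(Cl)c1ccc(OCc2ccccc2)c(-c2c(OC)cc(OCc3ccccc3)c3c(=O)cc(-c4ccc(OCc5ccccc5)cc4)oc23)c1 | intermediate
17 | 3-(benzyloxy)-5-methoxy-2-[(triphenylphosphoranylidene)acetyl]phenyl 4-(benzyloxy)-3-{5-(benzyloxy)-2-[4-(benzyloxy)phenyl]-7-methoxy-4-oxo-4H-chromen-8-yl}benzoate | COc1cc(OCc2ccccc2)c(C(=O)C=P(c2ccccc2)(c2ccccc2)c2ccccc2)c(OC(=O)c2ccc(OCc3ccccc3)c(-c3c(OC)cc(OCc4ccccc4)c4c(=O)cc(-c5ccc(OCc6ccccc6)cc5)oc34)c2)c1 | intermediate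
18 | 5-(benzyloxy)-2-{4-(benzyloxy)-3-[5-(benzyloxy)-2-(4-(benzyloxy)phenyl)-7-methoxy-4-oxo-4H-chromen-8-yl]phenyl}-7-methoxy-4H-chromen-4-one | COc1cc(OCc2ccccc2)c2c(=O)cc(-c3ccc(OCc4ccccc4)c(-c4c(OC)cc(OCc5ccccc5)c5c(=O)cc(-c6ccc(OCc7ccccc7)cc6)oc45)c3)oc2c1 | intermediate
19 | target | COc1cc(O)c2c(=O)cc(-c3ccc(O)c(-c4c(OC)cc(O)c5c(=O)cc(-c6ccc(O)cc6)oc45)c3)oc2c1 | target

Total step count: 13. Longest linear sequence: 9 steps (steps 1, 2, 3, 4, 7, 8, 11, 12, 13).

Steps most likely to fail

1. Step 12 (key step). The ylide may shift the aroyl group from oxygen to carbon with expulsion of the phenoxide and end as an unreactive diacyl ylide. Alternatively, the doubly ortho-flanked ylide may close so slowly that adventitious hydrolysis of the aryl ester wins. The fallback sets out from 11 and 2 and returns to the route at 18. Acid 11 is converted into chloride 16 as in step 11 and used to esterify the phenol of acetophenone 2 (Et3N, cat. 4-dimethylaminopyridine, CH2Cl2), which should give the 2-acetyl-3-(benzyloxy)-5-methoxyphenyl ester F1. Baker–Venkataraman rearrangement with LiN(SiMe3)2 in THF (−78 → 0 °C) should move the aroyl group to the acetyl carbon and give the 1,3-diketone F2. Cyclodehydration with NaOAc in AcOH at 110 °C, as in step 4, should then deliver 18.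

2. Step 7. Transmetalation onto the crowded C8'' palladium centre may be slower than protodeboronation of the ortho-alkoxy boronate and than reduction of the iodide, so that both partners are consumed without coupling. The fallback is a Negishi coupling that sets out from 8 and 6 and returns at 10. Iodide 8 undergoes iodine–magnesium exchange with i-PrMgCl·LiCl in THF at −30 °C, a temperature at which the ester is tolerated, to give the arylmagnesium chloride F3. ZnCl2 converts it into the arylzinc chloride F4, which is coupled with 6 using Pd(OAc)2/SPhos in THF at 60 °C. Under these anhydrous conditions the arylzinc reagent is not exposed to protodemetalation, and it does not add to the flavone carbonyl.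

3. Step 9. Bromine may be delivered to the very electron-rich ring (C3 or C5) instead of the enol, or the methyl ketone may be brominated twice. The fallback sets out from 2 and returns at 12. Ketone 2 is converted with Me3SiOTf/Et3N (2.2 equiv each, CH2Cl2, 0 °C) into the aryl silyl ether–silyl enol ether F5. This is treated with N-bromosuccinimide in THF at −78 °C, where the enol ether should react far faster than the arene. Aqueous work-up cleaves the aryl silyl ether and should return 12.

Further compounds
F1 | step 12 | 2-acetyl-3-(benzyloxy)-5-methoxyphenyl 4-(benzyloxy)-3-{5-(benzyloxy)-2-[4-(benzyloxy)phenyl]-7-methoxy-4-oxo-4H-chromen-8-yl}benzoate | CC(=O)c1c(OCc2ccccc2)cc(OC)cc1OC(=O)c1ccc(OCc2ccccc2)c(-c2c(OC)cc(OCc3ccccc3)c3c(=O)cc(-c4ccc(OCc5ccccc5)cc4)oc23)c1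
F2 | step 12 | 1-[2-(benzyloxy)-6-hydroxy-4-methoxyphenyl]-3-{4-(benzyloxy)-3-[5-(benzyloxy)-2-(4-(benzyloxy)phenyl)-7-methoxy-4-oxo-4H-chromen-8-yl]phenyl}propane-1,3-dione | COc1cc(O)c(C(=O)CC(=O)c2ccc(OCc3ccccc3)c(-c3c(OC)cc(OCc4ccccc4)c4c(=O)cc(-c5ccc(OCc6ccccc6)cc5)oc34)c2)c(OCc2ccccc2)c1
F3 | step 7 | [2-(benzyloxy)-5-(methoxycarbonyl)phenyl]magnesium chloride | COC(=O)c1ccc(OCc2ccccc2)c([Mg]Cl)c1
F4 | step 7 | [2-(benzyloxy)-5-(methoxycarbonyl)phenyl]zinc chloride | COC(=O)c1ccc(OCc2ccccc2)c([Zn]Cl)c1
F5 | step 9 | {1-[2-(benzyloxy)-4-methoxy-6-(trimethylsilyloxy)phenyl]vinyloxy}trimethylsilane | C=C(O[Si](C)(C)C)c1c(O[Si](C)(C)C)cc(OC)cc1OCc1ccccc1
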